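**Retrosynthetic overview**

- Ring numbering: C1 carries OAc, C2=C3 is the alkene with C3 bearing C7H2OBz, C4 carries OH, C5 OBz and C6 OH. The route rests on the cis C5–O/C6–O pair of the cyclohexene ring, flanked by the four-carbon unit C1–C4; this is the pattern of an arene cis-dihydrodiol with its residual diene.
- Target 20 ⇒ triol 17 by opening of a cyclic orthobenzoate on the cis C5,C6-diol. 17 ⇒ C4 ketone 16 by hydroxyl-directed reduction after ketal removal, because external hydride on the ketal is expected to enter anti to the dioxolane and give the C4 epimer.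
- 16 ⇒ enone 10 + formaldehyde (Morita–Baylis–Hillman, C3–C7 bond). 10 ⇒ bromodiene ketal 5 + O2 (singlet-oxygen [4+2] anti to the ketal forms C1–O and C4–O; the brominated C4 collapses to the ketone).
- 5 ⇒ diol 3 ⇒ bromobenzene + O2 (enzymatic cis-dihydroxylation sets C5 and C6).
- The only ring of the target, the carbocycle, is the benzene ring of bromobenzene; no ring-forming step is needed beyond temporary dioxolanes.

Key step: step 1

Assumption: the recombinant E. coli strain expressing toluene dioxygenase is treated as an available biocatalyst; the locants C1–C7 above are used for all intermediates ("route numbering").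

**Route**

Step 1
Reactants: 1 bromobenzene; 2 dioxygen
Product: 3 (1S,2S)-3-bromocyclohexa-3,5-diene-1,2-diol
Conditions: E. coli JM109(pDTG601) whole cells expressing toluene dioxygenase (IPTG-induced), glucose feed, air sparge, aqueous mineral salts medium, pH 7, 35 °C; EtOAc extraction of the clarified broth
Reagents that add atoms: dioxygen, O=O
Why: Toluene dioxygenase, a Rieske-type non-haem iron enzyme supplied with two electrons from NADH through its reductase and ferredoxin partners, binds O2 at its mononuclear iron site and transfers both oxygen atoms to one face of the arene bond next to the C–Br carbon, so that C5–O and C6–O form cis and aromaticity is lost. The closest known reaction type is the whole-cell cis-dihydroxylation of monohalobenzenes by this enzyme, which is preparative chemistry. No ring is closed. Both new stereocenters, C5 and C6, are fixed by the chiral active site (catalyst control), and with bromine on the carbon that becomes C4 they have the absolute configuration the target needs. The step needs regioselectivity for the bond adjacent to bromine, one enantiotopic face and no further oxidation: the single large substituent docks the arene in one orientation in the substrate pocket, and the recombinant host lacks the cis-diol dehydrogenase that would rearomatise 3 to the catechol.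

Step 2
Reactants: 3 (1S,2S)-3-bromocyclohexa-3,5-diene-1,2-diol; 4 2,2-dimethoxypropane
Product: 5 (3aS,7aS)-4-bromo-2,2-dimethyl-3a,7a-dihydro-1,3-benzodioxole
Conditions: 2,2-dimethoxypropane, p-TsOH·H2O (cat.), acetone, 0 °C → rt
Reagents that add atoms: 2,2-dimethoxypropane, COC(C)(C)OC
Why: Acid-catalysed transketalisation closes a cis-fused dioxolane on the cis C5,C6-diol without touching either stereocenter, and the ketal slows Diels–Alder dimerisation of the diene and shields one ring face for the next step.

Step 3
Reactants: 5 (3aS,7aS)-4-bromo-2,2-dimethyl-3a,7a-dihydro-1,3-benzodioxole; 2 dioxygen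
Product: 8 (3aS,7R,7aS)-7-hydroxy-2,2-dimethyl-7,7a-dihydro-1,3-benzodioxol-4(3aH)-one, via bromo endoperoxide 6 (not isolated), via gem-bromohydrin 7 (not isolated)
Conditions: O2, hν (visible), tetraphenylporphyrin (cat.), CH2Cl2, −20 °C; then thiourea, MeOH, −20 °C → rt
Reagents that add atoms: dioxygen, O=O
Why: Photosensitised singlet oxygen adds to the 1,3-diene in a [4+2] cycloaddition across C1 and C4 on the face opposite the cis-fused dioxolane, which sets C1–O trans to the C6 oxygen, and thiourea then reduces the O–O bond so that the C4 gem-bromohydrin loses HBr to give the C4 ketone conjugated with C2=C3, a sequence known for halodiene ketals.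

Step 4
Reactants: 8 hydroxy enone; 9 acetic anhydride
Product: 10 (1R,5S,6S)-1-acetoxy-5,6-(isopropylidenedioxy)cyclohex-2-en-4-one (route numbering)
Conditions: Ac2O, pyridine, CH2Cl2, 0 °C → rt
Reagents that add atoms: acetic anhydride, CC(=O)OC(C)=O
Why: Plain O-acylation of the secondary allylic C1 hydroxyl installs the acetate of the target at the point where C1–OH is the only free hydroxyl, so no protecting group is needed at C1.

Step 5
Reactants: 10 acetoxy enone; 11 formaldehyde
Product: 12 (1R,5S,6S)-1-acetoxy-3-(hydroxymethyl)-5,6-(isopropylidenedioxy)cyclohex-2-en-4-one (route numbering)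
Conditions: 37% aq. HCHO, imidazole, 1 M aq. NaHCO3, THF, rt
Reagents that add atoms: formaldehyde, C=O
Why: Morita–Baylis–Hillman reaction in which imidazole adds reversibly to C2, the C3 enolate undergoes aldol addition to formaldehyde and loss of imidazole returns the enone with the C7 hydroxymethyl group on C3, no stereocenter being formed and the weakly basic bicarbonate medium being chosen to spare the C1 acetate and to limit enolisation at C5.

Step 6
Reactants: 12 hydroxymethyl enone; 13 benzoyl chloride
Product: 14 (1R,5S,6S)-1-acetoxy-3-(benzoyloxymethyl)-5,6-(isopropylidenedioxy)cyclohex-2-en-4-one (route numbering)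
Conditions: BzCl, 2,4,6-collidine, CH2Cl2, 0 °C → rt
Reagents that add atoms: benzoyl chloride, O=C(Cl)c1ccccc1
Why: O-Benzoylation of the only free (primary, allylic) hydroxyl, with a hindered non-nucleophilic pyridine base so that the resulting allylic benzoate next to the enone is not attacked in an SN2′ sense.

Step 7
Reactants: 14 enone benzoate; 15 water
Product: 16 (1R,5S,6R)-1-acetoxy-3-(benzoyloxymethyl)-5,6-dihydroxycyclohex-2-en-4-one (route numbering; C5-OH and C6-OH cis, C1-OAc trans to C6-OH)
Conditions: TFA–H2O (4:1), 0 °C; evaporation with toluene, used directly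
Reagents that add atoms: none
Why: Acid hydrolysis of the isopropylidene ketal frees the C5 and C6 hydroxyls needed to direct the reduction, the esters being stable to cold aqueous trifluoroacetic acid and the short cold exposure limiting dehydration of the β-hydroxy ketone.

Step 8
Reactants: 16 dihydroxy enone
Product: 17 (1R,4S,5R,6R)-1-acetoxy-3-(benzoyloxymethyl)cyclohex-2-ene-4,5,6-triol (route numbering; C4-OH trans to C5-OH, C5-OH cis to C6-OH, C1-OAc trans to C6-OH)
Conditions: Me4NBH(OAc)3, MeCN–AcOH (1:1), −30 → 0 °C
Reagents that add atoms: none
Why: Hydroxyl-directed (Evans–Saksena) reduction in which the C6 hydroxyl β to the ketone, supported by the α-hydroxyl on C5, exchanges for acetate on boron and delivers hydride intramolecularly to the face of C4=O that carries these oxygens, so that the new C4 hydroxyl ends up on the opposite face, trans to the C5 oxygen and 1,3-anti to the C6 hydroxyl, while the weakly hydridic reagent leaves the esters and the conjugate position alone.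

Step 9
Reactants: 17 triol; 18 trimethyl orthobenzoate; 15 water
Product: 20 target CNP0169028.1, via cyclic orthobenzoate 19 (not isolated)
Conditions: PhC(OMe)3 (1.2 equiv), CSA (cat.), MeCN, rt; then 80% aq. AcOH, rt
Reagents that add atoms: trimethyl orthobenzoate, COC(OC)(OC)c1ccccc1; water, O
Why: Acid-catalysed orthoester exchange takes place on the only cis-diol (C5/C6) and mild aqueous acid then opens the 2-methoxy-2-phenyl-1,3-dioxolane through its hemi-orthoester, which by the usual stereoelectronic preference leaves the ester on the axial oxygen, expected to be O5 because the half-chair that relieves allylic 1,2-strain between the C3 side chain and the C4 hydroxyl places C4–O pseudoaxial, C5–O axial and C6–O equatorial.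

**Compound list**

1 | bromobenzene | Brc1ccccc1 | starting material
2 | dioxygen | O=O | starting material
3 | (1S,2S)-3-bromocyclohexa-3,5-diene-1,2-diol | C1=CC=C(Br)[C@@H](O)[C@H]1O | intermediate
4 | 2,2-dimethoxypropane | COC(C)(C)OC | starting material
5 | (3aS,7aS)-4-bromo-2,2-dimethyl-3a,7a-dihydro-1,3-benzodioxole | C1=CC=C(Br)[C@H]2OC(C)(C)O[C@@H]12 | intermediate
6 | bromo endoperoxide: C1–O–O–C4 bridge anti to the ketal, Br on bridgehead C4 | [C@H]12C=C[C@](Br)(OO1)[C@H]3OC(C)(C)O[C@@H]23 | intermediate
7 | gem-bromohydrin: C1-OH and C4(OH)Br, both hydroxyls anti to the ketal | O[C@@H]1C=C[C@](Br)(O)[C@H]2OC(C)(C)O[C@@H]12 | intermediate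
8 | (3aS,7R,7aS)-7-hydroxy-2,2-dimethyl-7,7a-dihydro-1,3-benzodioxol-4(3aH)-one | O[C@@H]1C=CC(=O)[C@H]2OC(C)(C)O[C@@H]12 | intermediate
9 | acetic anhydride | CC(=O)OC(C)=O | starting material
10 | (1R,5S,6S)-1-acetoxy-5,6-(isopropylidenedioxy)cyclohex-2-en-4-one (route numbering) | CC(=O)O[C@@H]1C=CC(=O)[C@H]2OC(C)(C)O[C@@H]12 | intermediate
11 | formaldehyde | C=O | starting material
12 | (1R,5S,6S)-1-acetoxy-3-(hydroxymethyl)-5,6-(isopropylidenedioxy)cyclohex-2-en-4-one (route numbering) | CC(=O)O[C@@H]1C=C(CO)C(=O)[C@H]2OC(C)(C)O[C@@H]12 | intermediate
13 | benzoyl chloride | O=C(Cl)c1ccccc1 | starting material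
14 | (1R,5S,6S)-1-acetoxy-3-(benzoyloxymethyl)-5,6-(isopropylidenedioxy)cyclohex-2-en-4-one (route numbering) | CC(=O)O[C@@H]1C=C(COC(=O)c3ccccc3)C(=O)[C@H]2OC(C)(C)O[C@@H]12 | intermediate
15 | water | O | starting material
16 | (1R,5S,6R)-1-acetoxy-3-(benzoyloxymethyl)-5,6-dihydroxycyclohex-2-en-4-one (route numbering) | CC(=O)O[C@@H]1C=C(COC(=O)c2ccccc2)C(=O)[C@@H](O)[C@H]1O | intermediate
17 | (1R,4S,5R,6R)-1-acetoxy-3-(benzoyloxymethyl)cyclohex-2-ene-4,5,6-triol (route numbering) | CC(=O)O[C@@H]1C=C(COC(=O)c2ccccc2)[C@H](O)[C@@H](O)[C@H]1O | intermediate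
18 | trimethyl orthobenzoate | COC(OC)(OC)c1ccccc1 | starting material
19 | cyclic orthobenzoate: 2-methoxy-2-phenyl-1,3-dioxolane on O5/O6 of 17 (both epimers at the orthoester carbon) | CC(=O)O[C@@H]1C=C(COC(=O)c2ccccc2)[C@H](O)[C@H]2OC(OC)(c3ccccc3)O[C@@H]12 | intermediate
20 | (1R,4S,5R,6S)-1-acetoxy-5-benzoyloxy-3-(benzoyloxymethyl)cyclohex-2-ene-4,6-diol (route numbering), CNP0169028.1 | CC(=O)O[C@@H]1C=C(COC(=O)c2ccccc2)[C@H](O)[C@@H](OC(=O)c2ccccc2)[C@H]1O | target

**Step count**

Total steps: 9. Longest linear sequence: 9 (fully linear from bromobenzene).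

**Steps most likely to fail**

1. Step 9, regioselection in the orthoester opening. If the other half-chair (C6–O axial) is populated, the hemi-orthoester opens towards the O6 benzoate, and benzoyl migration between O5 and O6 can further blur the outcome. The fallback sets out from 17 and uses the complementary regiochemical rule. Heating 17 with Bu2SnO in toluene with azeotropic removal of water should give the dibutylstannylene acetal F5 on the cis C5,C6-diol. Treating it with BzCl (1 equiv) at 0 °C acylates the equatorial oxygen of a cis-diol, the opposite of the orthoester rule, and the sequence comes back to the route at 20.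

2. Step 5, the Morita–Baylis–Hillman hydroxymethylation. Catalyst addition at C2 next to the acetoxy-bearing C1 may be slow. During a long reaction time, enolisation at C5 with β-elimination of the C6 oxygen (aromatisation) and hydrolysis of the acetate can compete. The fallback sets out from 10 and replaces the aldol step by cross-coupling. α-Iodination (I2, pyridine, CH2Cl2, 0 °C → rt) should give the α-iodo enone F1. Stille coupling with (tributylstannyl)methanol under Pd(PPh3)4 (zerovalent palladium) in dioxane at 80 °C then forms the C3–C7 bond and comes back to the route at 12.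

3. Step 8, the directed reduction. Facial selectivity may erode through non-directed hydride delivery or an unfavourable ring conformer, and the free α-ketol may isomerise or dehydrate before it is reduced. The fallback sets out from 14, keeps the ketal and sets C4 by inversion:
   - Reduction with NaBH4 and CeCl3·7H2O in MeOH at −78 °C (Luche conditions) should deliver hydride anti to the dioxolane and give the cis allylic alcohol F2.
   - Mitsunobu reaction with chloroacetic acid (PPh3, DIAD, toluene, 0 °C → rt) inverts C4 to the chloroacetate F3.
   - Thiourea with 2,6-lutidine in EtOH at 50 °C removes only the chloroacetyl group to give the C4 alcohol ketal F4.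
   - TFA–H2O at 0 °C hydrolyses the ketal and comes back to the route at 17.

**Further compounds**

F1 | step 5 | α-iodo enone: (1R,5S,6S)-1-acetoxy-3-iodo-5,6-(isopropylidenedioxy)cyclohex-2-en-4-one (route numbering) | CC(=O)O[C@@H]1C=C(I)C(=O)[C@H]2OC(C)(C)O[C@@H]12
F2 | step 8 | cis allylic alcohol: C4-OH on the same face as the C5,C6 ketal oxygens, C1-OAc and C7-OBz in place | CC(=O)O[C@@H]1C=C(COC(=O)c3ccccc3)[C@@H](O)[C@H]2OC(C)(C)O[C@@H]12
F3 | step 8 | inverted chloroacetate: C4-OC(O)CH2Cl trans to the C5 oxygen | CC(=O)O[C@@H]1C=C(COC(=O)c3ccccc3)[C@H](OC(=O)CCl)[C@H]2OC(C)(C)O[C@@H]12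
F4 | step 8 | C4 alcohol ketal: C4-OH trans to the C5 oxygen, C5,C6 ketal intact | CC(=O)O[C@@H]1C=C(COC(=O)c3ccccc3)[C@H](O)[C@H]2OC(C)(C)O[C@@H]12
F5 | step 9 | dibutylstannylene acetal of 17 on O5/O6 | CC(=O)O[C@@H]1C=C(COC(=O)c2ccccc2)[C@H](O)[C@H]2O[Sn](CCCC)(CCCC)O[C@@H]12
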